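**Retrosynthetic overview**

1. The three guaiacylglycerol 8‑O‑4 units are cut at C7–C8 (Evans syn aldols of aryloxyacetyl imides) and at the ArO–CH2 bonds, which leads back to (7S,8R,7′S,8′R)-syringaresinol 14, aldehyde 17 and fragment 2 (aldehyde 29, which already carries unit C).
2. The syn aldols give threo units: 7S,8S for A and B from the (R)-auxiliary, 7R,8R for C from the (S)-auxiliary. A and C are made erythro by Mitsunobu inversion at C7, and the 4-nitrobenzoate so formed serves as the C7 protecting group.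
3. The strategy rests on this feature: C7, C8, C8′ and C7′ of the 3,7-dioxabicyclo[3.3.0]octane core form a C2-symmetric 1,4-dioxygenated four-carbon chain. Its 1,4-diketone form is the oxidative dimer of one aroylacetate, with both C8 centres epimerizable.
4. All four core stereocentres are therefore set in one double dynamic kinetic transfer hydrogenation of diaroylsuccinate 7, with crosswise lactonization.
5. Ring order: the two γ-lactone rings (O7–C9′, then O7′–C9) in step 4; after reduction they are re-closed as the two tetrahydrofuran rings in step 6; no ring is formed later.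

Key step: step 4

Remark: lignan numbering is used (C7 benzylic, C8, C9; primes for the second half of the core; A, B, C for the glycerol units; TBS = tert-butyldimethylsilyl, TIPS = triisopropylsilyl). Both enantiomers of 4-benzyl-3-(chloroacetyl)oxazolidin-2-one are assumed to be commercial.

**Core (steps 1–7)**

Step 1
Reactants: 1 acetosyringone; 2 benzyl bromide
Product: 3 1-[4-(benzyloxy)-3,5-dimethoxyphenyl]ethan-1-one
Conditions: K2CO3, DMF, 60 °C
Reagents that add atoms: benzyl bromide (2), BrCc1ccccc1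
Why: Williamson etherification of the acidic, doubly ortho-substituted phenol with a reactive benzylic halide; no stereocentre is involved.

Step 2
Reactants: 3 1-[4-(benzyloxy)-3,5-dimethoxyphenyl]ethan-1-one; 4 dimethyl carbonate
Product: 5 methyl 3-[4-(benzyloxy)-3,5-dimethoxyphenyl]-3-oxopropanoate
Conditions: NaH (2.2 equiv), (MeO)2CO (excess), THF, reflux; then aq HCl
Reagents that add atoms: dimethyl carbonate (4), COC(=O)OC
Why: crossed Claisen condensation of the methyl ketone enolate with the non-enolizable carbonate, driven by irreversible deprotonation of the β-keto ester formed.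

Step 3
Reactants: 5 methyl 3-[4-(benzyloxy)-3,5-dimethoxyphenyl]-3-oxopropanoate (two molecules)
Product: 7 dimethyl 2,3-bis[4-(benzyloxy)-3,5-dimethoxybenzoyl]butanedioate (meso/dl mixture, stereolabile at C2 and C3), via α-iodo keto ester 6 (not isolated)
Conditions: NaH (1.0 equiv), THF, 0 °C; I2 (0.5 equiv), −78 °C → rt
Reagents that add atoms: none
Why: oxidative enolate dimerization (iodine coupling of β-keto ester enolates), in which half of the sodium enolate is iodinated to 6 and the other half displaces iodide by SN2; the two new centres are stereolabile and are deliberately left uncontrolled.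

Step 4
Reactants: 7 dimethyl 2,3-bis[4-(benzyloxy)-3,5-dimethoxybenzoyl]butanedioate
Product: 10 (1S,2S,5S,6S)-2,6-bis[4-(benzyloxy)-3,5-dimethoxyphenyl]-3,7-dioxabicyclo[3.3.0]octane-4,8-dione (cis-fused, both aryl groups exo), via hydroxy diester 8 (not isolated), via monolactone 9 (not isolated)
Conditions: RuCl(p-cymene)[(S,S)-TsDPEN] (2 mol %), HCO2H/Et3N (1:1), DMF, 30 °C; then 50 °C
Reagents that add atoms: none
Why: Proposed new method: the 18-electron hydride RuH(p-cymene)[(S,S)-TsDPEN] (divalent ruthenium) transfers hydride and proton to each aryl ketone through the outer-sphere six-membered transition state while C8 and C8′ of 7 epimerize through the β-keto ester enols, so the whole diastereomer mixture should drain into hydroxy diester 8; the closest known reaction type is the Noyori dynamic kinetic asymmetric (transfer) hydrogenation of α-substituted β-keto esters, which here must operate twice within one 2,3-diacylsuccinate. Each new 7-hydroxyl then adds to the ester carbonyl of the other half and expels methanol (5-exo-trig addition–elimination; O7–C9′ gives 9, O7′–C9 gives 10), which closes the two γ-lactone rings as a cis-fused bicycle. C7 and C7′ are set by the ligand (aryl group edge-on to the η6-arene, the sense that turns acetophenone into the (S)-alcohol); C8 and C8′ are set relative to them by the dynamic resolution, with the branched succinate carbon expected anti to the incoming hydride (Felkin–Anh), which gives the 7,8-syn relation and hence exo aryl groups. The step needs the same sense in both halves, which the C2-symmetric constitution secures with a single catalyst, and it needs reduction to outrun Paal–Knorr cyclodehydration of the 1,4-diketone, for which the weakly acidic 1:1 HCO2H/Et3N medium is chosen. Only the 8S,8′S hydroxy diester can lactonize twice to an exo,exo cis-fused bicycle, so stereochemical errors should end in different, separable compounds and the enantiomeric purity of crystalline 10 should exceed that of a single reduction.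

Step 5
Reactants: 10 exo,exo-dilactone
Product: 11 (1S,2R,3R,4S)-1,4-bis[4-(benzyloxy)-3,5-dimethoxyphenyl]-2,3-bis(hydroxymethyl)butane-1,4-diol
Conditions: LiAlH4, THF, 0 °C → rt; H2O/aq NaOH work-up
Reagents that add atoms: none
Why: hydride reduction of both lactones to the tetraol, which is faster than enolization and leaves the benzyl ethers and all four stereocentres untouched.

Step 6
Reactants: 11 tetraol
Product: 13 (7S,8R,7′S,8′R)-4,4′-di-O-benzylsyringaresinol, via bis(mesylate) 12 (not isolated)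
Conditions: MsCl (2.2 equiv), pyridine, 0 °C → rt
Reagents that add atoms: none
Why: primary-selective sulfonylation followed by double intramolecular Williamson etherification (5-exo-tet, benzylic hydroxyl onto CH2OMs) should close both tetrahydrofuran rings; no bond to C7 or C7′ is broken, so the exo aryl configuration from step 4 is retained, and the cis fusion follows from C8/C8′.

Step 7
Reactants: 13 di-O-benzylsyringaresinol
Product: 14 (7S,8R,7′S,8′R)-syringaresinol
Conditions: H2 (1 atm), Pd/C, EtOAc, rt, stopped after uptake of 2 equiv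
Reagents that add atoms: none
Why: hydrogenolysis of the two aryl benzyl ethers, which is faster than cleavage of the dialkyl benzylic C–O bonds of the furofuran under neutral conditions.

**Fragment 2 (steps 8–14)**

Step 8
Reactants: 15 vanillin; 16 chlorotriisopropylsilane
Product: 17 3-methoxy-4-[(triisopropylsilyl)oxy]benzaldehyde
Conditions: imidazole, DMF, rt
Reagents that add atoms: chlorotriisopropylsilane (16), CC(C)[Si](Cl)(C(C)C)C(C)C
Why: silylation of the phenol gives a base-robust aryl silyl ether that is removed by fluoride at the end.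

Step 9
Reactants: 18 trans-isoeugenol; 19 (S)-4-benzyl-3-(chloroacetyl)oxazolidin-2-one
Product: 20 (S)-4-benzyl-3-{2-[2-methoxy-4-((E)-prop-1-enyl)phenoxy]acetyl}oxazolidin-2-one
Conditions: K2CO3, MeCN, 50 °C
Reagents that add atoms: (S)-4-benzyl-3-(chloroacetyl)oxazolidin-2-one (19), O=C1OC[C@H](Cc2ccccc2)N1C(=O)CCl
Why: Williamson etherification, in which SN2 at the activated α-chloro carbon is much faster than acyl transfer from the imide; the propenyl group is the masked aldehyde of ring B.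

Step 10
Reactants: 20 aryloxyacetyl imide; 17 3-methoxy-4-[(triisopropylsilyl)oxy]benzaldehyde
Product: 22 (S)-4-benzyl-3-{(2S,3R)-3-hydroxy-3-[3-methoxy-4-(triisopropylsilyloxy)phenyl]-2-[2-methoxy-4-((E)-prop-1-enyl)phenoxy]propanoyl}oxazolidin-2-one, via Z boron enolate 21 (not isolated)
Conditions: Bu2BOTf, i-Pr2NEt, CH2Cl2, −78 → 0 °C; 17, −78 → 0 °C; then pH 7 buffer, MeOH, H2O2, 0 °C
Reagents that add atoms: aldehyde 17, O=Cc1ccc(O[Si](C(C)C)(C(C)C)C(C)C)c(OC)c1
Why: Evans syn aldol; the Z boron enolate reacts through a Zimmerman–Traxler chair on the face away from the auxiliary benzyl group, which sets 2S,3R (syn).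

Step 11
Reactants: 22 syn-aldol adduct
Product: 23 (1R,2R)-1-[3-methoxy-4-(triisopropylsilyloxy)phenyl]-2-[2-methoxy-4-((E)-prop-1-enyl)phenoxy]propane-1,3-diol (threo)
Conditions: LiBH4, THF, H2O (1 equiv), 0 °C
Reagents that add atoms: none
Why: reductive cleavage of the N-acyloxazolidinone to the primary alcohol, without retro-aldol and with recovery of the auxiliary.

Step 12
Reactants: 23 threo diol; 24 tert-butylchlorodimethylsilane
Product: 25 (1R,2R)-3-[(tert-butyldimethylsilyl)oxy]-1-[3-methoxy-4-(triisopropylsilyloxy)phenyl]-2-[2-methoxy-4-((E)-prop-1-enyl)phenoxy]propan-1-ol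
Conditions: TBSCl (1.1 equiv), imidazole, CH2Cl2, 0 °C
Reagents that add atoms: tert-butylchlorodimethylsilane (24), CC(C)(C)[Si](C)(C)Cl
Why: silylation selective for the primary over the hindered secondary benzylic hydroxyl.

Step 13
Reactants: 25 mono-TBS ether; 26 4-nitrobenzoic acid
Product: 27 (1S,2R)-3-[(tert-butyldimethylsilyl)oxy]-1-[3-methoxy-4-(triisopropylsilyloxy)phenyl]-2-[2-methoxy-4-((E)-prop-1-enyl)phenoxy]propyl 4-nitrobenzoate (erythro)
Conditions: PPh3, DIAD, 4-O2NC6H4CO2H, toluene/THF, 0 °C → rt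
Reagents that add atoms: 4-nitrobenzoic acid (26), OC(=O)c1ccc(cc1)[N+](=O)[O-]
Why: Mitsunobu reaction; SN2 displacement of the alkoxyphosphonium by the acidic carboxylate inverts C7 (threo → erythro, 7S,8R), and the ester serves as the C7 protecting group.

Step 14
Reactants: 27 erythro 4-nitrobenzoate; 28 sodium periodate
Product: 29 (1S,2R)-3-[(tert-butyldimethylsilyl)oxy]-2-(4-formyl-2-methoxyphenoxy)-1-[3-methoxy-4-(triisopropylsilyloxy)phenyl]propyl 4-nitrobenzoate
Conditions: OsO4 (cat.), NaIO4, 2,6-lutidine, dioxane/H2O, rt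
Reagents that add atoms: sodium periodate (28), [Na+].[O-]I(=O)(=O)=O
Why: Lemieux–Johnson oxidative cleavage of the electron-rich propenyl group to the aryl aldehyde; esters and silyl ethers are inert.

**Assembly (steps 15–24)**

Step 15
Reactants: 14 syringaresinol (3 equiv, excess recovered); 30 (R)-4-benzyl-3-(chloroacetyl)oxazolidin-2-one
Product: 31 4-O-{2-[(R)-4-benzyl-2-oxooxazolidin-3-yl]-2-oxoethyl}syringaresinol
Conditions: K2CO3, MeCN, 40 °C
Reagents that add atoms: (R)-4-benzyl-3-(chloroacetyl)oxazolidin-2-one (30), O=C1OC[C@@H](Cc2ccccc2)N1C(=O)CCl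
Why: Williamson mono-etherification of one of the two equivalent phenols; the excess of 14 keeps bis-alkylation low.

Step 16
Reactants: 31 mono-ether; 32 benzoyl chloride
Product: 33 4′-O-benzoate of 31
Conditions: BzCl, Et3N, DMAP (cat.), CH2Cl2, 0 °C
Reagents that add atoms: benzoyl chloride (32), O=C(Cl)c1ccccc1
Why: acylation masks the remaining phenol with a non-enolizable ester that the next hydride step removes without an extra operation.

Step 17
Reactants: 33 benzoate imide; 17 3-methoxy-4-[(triisopropylsilyl)oxy]benzaldehyde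
Product: 35 (R)-4-benzyl-3-[(2R,3S)-2-(4′-O-benzoylsyringaresinol-4-O-yl)-3-hydroxy-3-{3-methoxy-4-(triisopropylsilyloxy)phenyl}propanoyl]oxazolidin-2-one, via Z boron enolate 34 (not isolated)
Conditions: Bu2BOTf, i-Pr2NEt, CH2Cl2, −78 → 0 °C; 17, −78 → 0 °C; then pH 7 buffer, MeOH, H2O2, 0 °C
Reagents that add atoms: aldehyde 17, O=Cc1ccc(O[Si](C(C)C)(C(C)C)C(C)C)c(OC)c1
Why: Evans syn aldol of the imide Z boron enolate (the benzoate cannot enolize); the (R)-auxiliary sets 2R,3S through the chair transition state.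

Step 18
Reactants: 35 syn-aldol adduct
Product: 36 syringaresinol 4-O-[(1S,2S)-1,3-dihydroxy-1-{3-methoxy-4-(triisopropylsilyloxy)phenyl}propan-2-yl] ether (unit A threo; 4′-OH free)
Conditions: LiBH4 (excess), THF/MeOH, 0 °C → rt
Reagents that add atoms: none
Why: LiBH4 reduces the N-acyloxazolidinone to the primary alcohol and reductively cleaves the aryl benzoate, which frees the second core phenol in the same operation.

Step 19
Reactants: 36 phenol diol; 30 (R)-4-benzyl-3-(chloroacetyl)oxazolidin-2-one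
Product: 37 ether of 36 bearing the 2-[(R)-4-benzyl-2-oxooxazolidin-3-yl]-2-oxoethyl group at O4′
Conditions: K2CO3, MeCN, 40 °C
Reagents that add atoms: (R)-4-benzyl-3-(chloroacetyl)oxazolidin-2-one (30), O=C1OC[C@@H](Cc2ccccc2)N1C(=O)CCl
Why: Williamson etherification; carbonate deprotonates only the phenol, so the two alcohols and the bulky aryl TIPS ether are left alone.

Step 20
Reactants: 37 diol imide; 24 tert-butylchlorodimethylsilane
Product: 38 9A-O-TBS ether of 37
Conditions: TBSCl (1.1 equiv), imidazole, CH2Cl2, 0 °C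
Reagents that add atoms: tert-butylchlorodimethylsilane (24), CC(C)(C)[Si](C)(C)Cl
Why: primary-selective silylation leaves only the benzylic 7A-hydroxyl free for inversion.

Step 21
Reactants: 38 mono-TBS ether; 26 4-nitrobenzoic acid
Product: 39 7A-inverted 4-nitrobenzoate of 38 (unit A erythro, 7R,8S)
Conditions: PPh3, DIAD, 4-O2NC6H4CO2H, toluene/THF, 0 °C → rt
Reagents that add atoms: 4-nitrobenzoic acid (26), OC(=O)c1ccc(cc1)[N+](=O)[O-]
Why: Mitsunobu inversion (SN2) at C7A converts threo 7S,8S into erythro 7R,8S; the imide is not a pronucleophile, and the ester protects O7A through the next step.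

Step 22
Reactants: 39 erythro imide; 29 fragment 2 aldehyde
Product: 41 syn-aldol adduct with 2R,3S at the new centres (imide carbon C8B bearing the core aryloxy group, carbinol C7B bearing ring B), via Z boron enolate 40 (not isolated)
Conditions: Bu2BOTf, i-Pr2NEt, CH2Cl2, −78 → 0 °C; 29 (1.3 equiv), −78 → 0 °C; then pH 7 buffer, MeOH, H2O2, 0 °C
Reagents that add atoms: aldehyde 29, CC(C)(C)[Si](C)(C)OC[C@@H](Oc1ccc(C=O)cc1OC)[C@@H](OC(=O)c1ccc(cc1)[N+](=O)[O-])c1ccc(O[Si](C(C)C)(C(C)C)C(C)C)c(OC)c1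
Why: Evans syn aldol, the reaction type already used in steps 10 and 17; the (R)-auxiliary controls both new centres (2R,3S, which becomes threo 7S,8S of unit B) and overrides the remote stereocentres of the aldehyde.

Step 23
Reactants: 41 aldol adduct
Product: 42 target protected as 9A-O-TBS, 9C-O-TBS and aryl O-TIPS ethers on the guaiacyl rings of units A and C
Conditions: LiBH4 (excess), THF/MeOH, 0 °C → rt
Reagents that add atoms: none
Why: LiBH4 reduces the N-acyloxazolidinone to the 9B alcohol and both 4-nitrobenzoates to the free 7A and 7C alcohols, while nitro groups and silyl ethers are not attacked.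

Step 24
Reactants: 42 tetrasilyl ether
Product: 43 target CNP0316493.3
Conditions: Bu4NF (TBAF), AcOH, THF, 0 °C → rt
Reagents that add atoms: none
Why: fluoride-mediated global desilylation (two alkyl TBS and two aryl TIPS ethers) in a buffered medium that spares the acid-sensitive benzylic alcohols and furofuran ethers; no stereocentre is touched.

**Compound list**

1 | acetosyringone | CC(=O)c1cc(OC)c(O)c(OC)c1 | starting material
2 | benzyl bromide | BrCc1ccccc1 | starting material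
3 | 1-[4-(benzyloxy)-3,5-dimethoxyphenyl]ethan-1-one | CC(=O)c1cc(OC)c(OCc2ccccc2)c(OC)c1 | intermediate
4 | dimethyl carbonate | COC(=O)OC | starting material
5 | methyl 3-[4-(benzyloxy)-3,5-dimethoxyphenyl]-3-oxopropanoate | COC(=O)CC(=O)c1cc(OC)c(OCc2ccccc2)c(OC)c1 | intermediate
6 | methyl 3-[4-(benzyloxy)-3,5-dimethoxyphenyl]-2-iodo-3-oxopropanoate (racemic, not isolated) | COC(=O)C(I)C(=O)c1cc(OC)c(OCc2ccccc2)c(OC)c1 | intermediate
7 | dimethyl 2,3-bis[4-(benzyloxy)-3,5-dimethoxybenzoyl]butanedioate (stereolabile) | COC(=O)C(C(=O)c1cc(OC)c(OCc2ccccc2)c(OC)c1)C(C(=O)OC)C(=O)c1cc(OC)c(OCc2ccccc2)c(OC)c1 | intermediate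
8 | dimethyl (2S,3S)-2,3-bis{(S)-[4-(benzyloxy)-3,5-dimethoxyphenyl](hydroxy)methyl}butanedioate (not isolated) | COc1cc(cc(OC)c1OCc1ccccc1)[C@@H](O)[C@@H](C(=O)OC)[C@H](C(=O)OC)[C@H](O)c1cc(OC)c(OCc2ccccc2)c(OC)c1 | intermediate
9 | methyl (2S,3S,4S)-2-[4-(benzyloxy)-3,5-dimethoxyphenyl]-4-{(S)-[4-(benzyloxy)-3,5-dimethoxyphenyl](hydroxy)methyl}-5-oxooxolane-3-carboxylate (not isolated) | COc1cc(cc(OC)c1OCc1ccccc1)[C@H]1OC(=O)[C@H]([C@H](O)c2cc(OC)c(OCc3ccccc3)c(OC)c2)[C@@H]1C(=O)OC | intermediate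
10 | (1S,2S,5S,6S)-2,6-bis[4-(benzyloxy)-3,5-dimethoxyphenyl]-3,7-dioxabicyclo[3.3.0]octane-4,8-dione | COc1cc(cc(OC)c1OCc1ccccc1)[C@H]1OC(=O)[C@H]2[C@@H]1C(=O)O[C@@H]2c1cc(OC)c(OCc2ccccc2)c(OC)c1 | intermediate
11 | (1S,2R,3R,4S)-1,4-bis[4-(benzyloxy)-3,5-dimethoxyphenyl]-2,3-bis(hydroxymethyl)butane-1,4-diol | COc1cc(cc(OC)c1OCc1ccccc1)[C@@H](O)[C@@H](CO)[C@H](CO)[C@H](O)c1cc(OC)c(OCc2ccccc2)c(OC)c1 | intermediate
12 | bis(primary methanesulfonate) of 11 (not isolated) | COc1cc(cc(OC)c1OCc1ccccc1)[C@@H](O)[C@@H](COS(C)(=O)=O)[C@H](COS(C)(=O)=O)[C@H](O)c1cc(OC)c(OCc2ccccc2)c(OC)c1 | intermediate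
13 | (7S,8R,7′S,8′R)-4,4′-di-O-benzylsyringaresinol | COc1cc(cc(OC)c1OCc1ccccc1)[C@H]1OC[C@H]2[C@@H]1CO[C@@H]2c1cc(OC)c(OCc2ccccc2)c(OC)c1 | intermediate
14 | (7S,8R,7′S,8′R)-syringaresinol | COc1cc(cc(OC)c1O)[C@H]1OC[C@H]2[C@@H]1CO[C@@H]2c1cc(OC)c(O)c(OC)c1 | intermediate
15 | vanillin | O=Cc1ccc(O)c(OC)c1 | starting material
16 | chlorotriisopropylsilane | CC(C)[Si](Cl)(C(C)C)C(C)C | starting material
17 | 3-methoxy-4-[(triisopropylsilyl)oxy]benzaldehyde | O=Cc1ccc(O[Si](C(C)C)(C(C)C)C(C)C)c(OC)c1 | intermediate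
18 | trans-isoeugenol | C/C=C/c1ccc(O)c(OC)c1 | starting material
19 | (S)-4-benzyl-3-(chloroacetyl)oxazolidin-2-one | O=C1OC[C@H](Cc2ccccc2)N1C(=O)CCl | starting material
20 | (S)-4-benzyl-3-{2-[2-methoxy-4-((E)-prop-1-enyl)phenoxy]acetyl}oxazolidin-2-one | O=C1OC[C@H](Cc2ccccc2)N1C(=O)COc1ccc(/C=C/C)cc1OC | intermediate
21 | Z dibutylboron enolate of 20 (not isolated) | O=C1OC[C@H](Cc2ccccc2)N1/C(OB(CCCC)CCCC)=C/Oc1ccc(/C=C/C)cc1OC | intermediate
22 | (2S,3R) syn-aldol adduct of 20 and 17 | O=C1OC[C@H](Cc2ccccc2)N1C(=O)[C@@H](Oc1ccc(/C=C/C)cc1OC)[C@H](O)c1ccc(O[Si](C(C)C)(C(C)C)C(C)C)c(OC)c1 | intermediate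
23 | (1R,2R)-threo diol of unit C on the isoeugenol ring | OC[C@@H](Oc1ccc(/C=C/C)cc1OC)[C@H](O)c1ccc(O[Si](C(C)C)(C(C)C)C(C)C)c(OC)c1 | intermediate
24 | tert-butylchlorodimethylsilane | CC(C)(C)[Si](C)(C)Cl | starting material
25 | 3-O-TBS ether of 23 | CC(C)(C)[Si](C)(C)OC[C@@H](Oc1ccc(/C=C/C)cc1OC)[C@H](O)c1ccc(O[Si](C(C)C)(C(C)C)C(C)C)c(OC)c1 | intermediate
26 | 4-nitrobenzoic acid | OC(=O)c1ccc(cc1)[N+](=O)[O-] | starting material
27 | (1S,2R)-erythro 4-nitrobenzoate from 25 | CC(C)(C)[Si](C)(C)OC[C@@H](Oc1ccc(/C=C/C)cc1OC)[C@@H](OC(=O)c1ccc(cc1)[N+](=O)[O-])c1ccc(O[Si](C(C)C)(C(C)C)C(C)C)c(OC)c1 | intermediate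
28 | sodium periodate | [Na+].[O-]I(=O)(=O)=O | starting material
29 | fragment 2 aldehyde, (1S,2R)-3-(TBS-oxy)-2-(4-formyl-2-methoxyphenoxy)-1-[3-methoxy-4-(TIPS-oxy)phenyl]propyl 4-nitrobenzoate | CC(C)(C)[Si](C)(C)OC[C@@H](Oc1ccc(C=O)cc1OC)[C@@H](OC(=O)c1ccc(cc1)[N+](=O)[O-])c1ccc(O[Si](C(C)C)(C(C)C)C(C)C)c(OC)c1 | intermediate
30 | (R)-4-benzyl-3-(chloroacetyl)oxazolidin-2-one | O=C1OC[C@@H](Cc2ccccc2)N1C(=O)CCl | starting material
31 | 4-O-{2-[(R)-4-benzyl-2-oxooxazolidin-3-yl]-2-oxoethyl}syringaresinol | O=C1OC[C@@H](Cc2ccccc2)N1C(=O)COc1c(OC)cc(cc1OC)[C@H]1OC[C@H]2[C@@H]1CO[C@@H]2c1cc(OC)c(O)c(OC)c1 | intermediate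
32 | benzoyl chloride | O=C(Cl)c1ccccc1 | starting material
33 | 4′-O-benzoate of 31 | O=C1OC[C@@H](Cc2ccccc2)N1C(=O)COc1c(OC)cc(cc1OC)[C@H]1OC[C@H]2[C@@H]1CO[C@@H]2c1cc(OC)c(OC(=O)c2ccccc2)c(OC)c1 | intermediate
34 | Z dibutylboron enolate of 33 (not isolated) | O=C1OC[C@@H](Cc2ccccc2)N1/C(OB(CCCC)CCCC)=C/Oc1c(OC)cc(cc1OC)[C@H]1OC[C@H]2[C@@H]1CO[C@@H]2c1cc(OC)c(OC(=O)c2ccccc2)c(OC)c1 | intermediate
35 | (2R,3S) syn-aldol adduct of 33 and 17 | O=C1OC[C@@H](Cc2ccccc2)N1C(=O)[C@H](Oc1c(OC)cc(cc1OC)[C@H]1OC[C@H]2[C@@H]1CO[C@@H]2c1cc(OC)c(OC(=O)c2ccccc2)c(OC)c1)[C@@H](O)c1ccc(O[Si](C(C)C)(C(C)C)C(C)C)c(OC)c1 | intermediate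
36 | syringaresinol 4-O-[(1S,2S)-1,3-dihydroxy-1-{3-methoxy-4-(TIPS-oxy)phenyl}propan-2-yl] ether | OC[C@H](Oc1c(OC)cc(cc1OC)[C@H]1OC[C@H]2[C@@H]1CO[C@@H]2c1cc(OC)c(O)c(OC)c1)[C@@H](O)c1ccc(O[Si](C(C)C)(C(C)C)C(C)C)c(OC)c1 | intermediate
37 | 36 alkylated at O4′ with the (R)-glycolyl imide | OC[C@H](Oc1c(OC)cc(cc1OC)[C@H]1OC[C@H]2[C@@H]1CO[C@@H]2c1cc(OC)c(OCC(=O)N2C(=O)OC[C@H]2Cc2ccccc2)c(OC)c1)[C@@H](O)c1ccc(O[Si](C(C)C)(C(C)C)C(C)C)c(OC)c1 | intermediate
38 | 9A-O-TBS ether of 37 | CC(C)(C)[Si](C)(C)OC[C@H](Oc1c(OC)cc(cc1OC)[C@H]1OC[C@H]2[C@@H]1CO[C@@H]2c1cc(OC)c(OCC(=O)N2C(=O)OC[C@H]2Cc2ccccc2)c(OC)c1)[C@@H](O)c1ccc(O[Si](C(C)C)(C(C)C)C(C)C)c(OC)c1 | intermediate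
39 | 7A-inverted 4-nitrobenzoate of 38 (unit A 7R,8S) | CC(C)(C)[Si](C)(C)OC[C@H](Oc1c(OC)cc(cc1OC)[C@H]1OC[C@H]2[C@@H]1CO[C@@H]2c1cc(OC)c(OCC(=O)N2C(=O)OC[C@H]2Cc2ccccc2)c(OC)c1)[C@H](OC(=O)c1ccc(cc1)[N+](=O)[O-])c1ccc(O[Si](C(C)C)(C(C)C)C(C)C)c(OC)c1 | intermediate
40 | Z dibutylboron enolate of 39 (not isolated) | CC(C)(C)[Si](C)(C)OC[C@H](Oc1c(OC)cc(cc1OC)[C@H]1OC[C@H]2[C@@H]1CO[C@@H]2c1cc(OC)c(O/C=C(/N2C(=O)OC[C@H]2Cc2ccccc2)OB(CCCC)CCCC)c(OC)c1)[C@H](OC(=O)c1ccc(cc1)[N+](=O)[O-])c1ccc(O[Si](C(C)C)(C(C)C)C(C)C)c(OC)c1 | intermediate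
41 | (2R,3S) syn-aldol adduct of 39 and 29 | CC(C)(C)[Si](C)(C)OC[C@H](Oc1c(OC)cc(cc1OC)[C@H]1OC[C@H]2[C@@H]1CO[C@@H]2c1cc(OC)c(O[C@@H](C(=O)N2C(=O)OC[C@H]2Cc2ccccc2)[C@@H](O)c2ccc(O[C@H](CO[Si](C)(C)C(C)(C)C)[C@@H](OC(=O)c3ccc(cc3)[N+](=O)[O-])c3ccc(O[Si](C(C)C)(C(C)C)C(C)C)c(OC)c3)c(OC)c2)c(OC)c1)[C@H](OC(=O)c1ccc(cc1)[N+](=O)[O-])c1ccc(O[Si](C(C)C)(C(C)C)C(C)C)c(OC)c1 | intermediate
42 | target as 9A,9C-bis(TBS) ether and bis(aryl TIPS) ether | CC(C)(C)[Si](C)(C)OC[C@H](Oc1c(OC)cc(cc1OC)[C@H]1OC[C@H]2[C@@H]1CO[C@@H]2c1cc(OC)c(O[C@@H](CO)[C@@H](O)c2ccc(O[C@H](CO[Si](C)(C)C(C)(C)C)[C@@H](O)c3ccc(O[Si](C(C)C)(C(C)C)C(C)C)c(OC)c3)c(OC)c2)c(OC)c1)[C@H](O)c1ccc(O[Si](C(C)C)(C(C)C)C(C)C)c(OC)c1 | intermediate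
43 | CNP0316493.3 | COc1cc([C@@H](O)[C@H](CO)Oc2c(OC)cc([C@H]3OC[C@H]4[C@@H]3CO[C@@H]4c3cc(OC)c(O[C@@H](CO)[C@@H](O)c4ccc(O[C@H](CO)[C@@H](O)c5ccc(O)c(OC)c5)c(OC)c4)c(OC)c3)cc2OC)ccc1O | target

**Step count**

Total: 24 steps. Longest linear sequence: 17 steps (steps 1–7 and 15–24); fragment 2 takes 7 steps (8–14) and joins at step 22.

**Steps most likely to fail, with fallbacks**

Step 4 (the proposed new method). The ketone reduction may lag behind cyclodehydration of the 1,4-diketone to a furan, or the dynamic resolution may give the 7,8-anti relation in one or both halves, so that the crosswise lactonization stops at a hydroxy ester. The fallback sets out from 7 and returns to the route at 10. Both ketones are reduced without chiral control (NaBH4, MeOH/THF, 0 °C, the known passage from 2,3-diaroylsuccinates to these bislactones) and lactonization is completed with TsOH in toluene. This should give the exo,exo-dilactone as the racemate, that is 10 together with its mirror image, the (1R,2R,5R,6R)-dilactone F1. Preparative chromatography on a chiral stationary phase (cellulose tris(3,5-dimethylphenylcarbamate)) would then deliver 10 for step 5.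

Step 21. The electron-rich benzylic alkoxyphosphonium may ionize before the carboxylate attacks, which would erode the inversion (partial retention) or lead to elimination. The fallback sets out from 38 and returns at 39. The 7A-hydroxyl is oxidized with Dess–Martin periodinane (NaHCO3, CH2Cl2) to the aryl ketone F2. Chelation-controlled reduction with Zn(BH4)2 (Et2O, −40 °C; zinc bridging the carbonyl and the 8-aryloxy oxygen, hydride entering opposite the CH2OTBS group) should give the erythro (7R,8S) alcohol F3. Acylation with 4-nitrobenzoyl chloride in pyridine then leads to 39.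

Step 15. The excess phenoxide may take the acyl group from the imide instead of displacing chloride, and the statistical etherification may run on to the bis-ether. The fallback sets out from 14 and returns at 33, which makes steps 15 and 16 unnecessary. Mono-alkylation of 14 with benzyl bromoacetate (1 equiv, K2CO3, MeCN) should give the benzyl aryloxyacetate F4. Benzoylation of the second phenol (BzCl, Et3N, DMAP) gives the benzoate benzyl ester F5. Hydrogenolysis (H2, Pd/C, EtOAc) frees the aryloxyacetic acid F6. This acid is coupled with (R)-4-benzyloxazolidin-2-one (DCC, DMAP, CH2Cl2) to give 33 for step 17.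

**Further compounds**

F1 | step 4 | (1R,2R,5R,6R)-2,6-bis[4-(benzyloxy)-3,5-dimethoxyphenyl]-3,7-dioxabicyclo[3.3.0]octane-4,8-dione (enantiomer of 10) | COc1cc(cc(OC)c1OCc1ccccc1)[C@@H]1OC(=O)[C@@H]2[C@H]1C(=O)O[C@H]2c1cc(OC)c(OCc2ccccc2)c(OC)c1
F2 | step 21 | 7A-ketone from 38 (8S) | CC(C)(C)[Si](C)(C)OC[C@H](Oc1c(OC)cc(cc1OC)[C@H]1OC[C@H]2[C@@H]1CO[C@@H]2c1cc(OC)c(OCC(=O)N2C(=O)OC[C@H]2Cc2ccccc2)c(OC)c1)C(=O)c1ccc(O[Si](C(C)C)(C(C)C)C(C)C)c(OC)c1
F3 | step 21 | erythro (7R,8S) alcohol, 7A-epimer of 38 | CC(C)(C)[Si](C)(C)OC[C@H](Oc1c(OC)cc(cc1OC)[C@H]1OC[C@H]2[C@@H]1CO[C@@H]2c1cc(OC)c(OCC(=O)N2C(=O)OC[C@H]2Cc2ccccc2)c(OC)c1)[C@H](O)c1ccc(O[Si](C(C)C)(C(C)C)C(C)C)c(OC)c1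
F4 | step 15 | benzyl 2-(syringaresinol-4-O-yl)acetate | O=C(COc1c(OC)cc(cc1OC)[C@H]1OC[C@H]2[C@@H]1CO[C@@H]2c1cc(OC)c(O)c(OC)c1)OCc1ccccc1
F5 | step 15 | benzyl 2-(4′-O-benzoylsyringaresinol-4-O-yl)acetate | O=C(COc1c(OC)cc(cc1OC)[C@H]1OC[C@H]2[C@@H]1CO[C@@H]2c1cc(OC)c(OC(=O)c2ccccc2)c(OC)c1)OCc1ccccc1
F6 | step 15 | 2-(4′-O-benzoylsyringaresinol-4-O-yl)acetic acid | OC(=O)COc1c(OC)cc(cc1OC)[C@H]1OC[C@H]2[C@@H]1CO[C@@H]2c1cc(OC)c(OC(=O)c2ccccc2)c(OC)c1
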